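The constant I need can be read off the flask asked about, the east run followed so far, if I replace its falling curve by the curve's mean.

in all of them: initiator 76 mM
- east: substrate 1 M; coupling partner 0.80 M; temperature 40 °C; the very flask that is asked about, followed so far
- north: substrate 1.5 M; coupling partner 0.80 M; temperature 46 °C; run made earlier
- flask: substrate 1.0 M; coupling partner 0.800 M; temperature 40 °C; time 4.0 min

east run (percent of the substrate charged)

| time / min | target / % | substrate / % |
|---|---|---|
| 0.333 | 66.7 | 30.4 |
| 0.833 | 70.9 | 22.7 |
| 1.50 | 66.8 | 24.2 |
| 2.50 | 60.4 | 21.9 |

north run (percent of the substrate charged)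

| time / s | target / % | substrate / % |
|---|---|---|
| 10.0 | 41.6 | 56.7 |
| 20.0 | 48.4 | 48.5 |
| 40.0 | 47.4 | 47.1 |
| 90.0 | 39.5 | 49.5 |

(standard deviation of a reading: 1 percentage point)

* target, in percent of the substrate first charged, at 4.0 min
* the option that brings most further target ("none" if no option brings more than 2 percentage points) (Thursday's / Friday's / Wednesday's / Tuesday's / none)
* target present, with what was taken out counted in, in percent of the substrate first charged, after Thursday's
* target present, with what was taken out counted in, in percent of the substrate first charged, after Wednesday's

- Thursday's: change nothing and wait 4.0 min more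
- Friday's: at 4.0 min take out 90 % of the target then present, then wait 4.0 min
- Wednesday's: at 4.0 min add coupling partner, 50.0 % of the amount charged, then wait 4.0 min
- Tuesday's: at 4.0 min raise the temperature by 15 K, then wait 4.0 min

- target taken out counts as made
- additions bring no volume worth counting

In the east run the target falls from 70.9 % at 0.833 min to 60.4 % at 2.50 min. That is 11 percentage points lost around a mean of 65.7 % in 1.67 min, so I read 0.0959 min⁻¹ as the loss constant, the share of the target present that goes each minute once none is being made. But is none being made? The substrate moves 0.8 points over that stretch, against a scatter of 1 point, so I take it as flat. In the east run its last 3 readings average 22.9 %, near the 20.0 % that [coupling partner]/[substrate] allows, and in the north run they average 48.4 % against 46.7 %. The partner therefore looks like the limiting reagent.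

Two readings carry this constant, so it is uncertain by about 13.5 %. Does the mean itself cost anything? Over 4.0 min the mean rule keeps 0.678 of the target and the exponential keeps 0.681, so the two part by 0.00327. Carrying the last reading forward by the same rule gives 52.3 % at 4.0 min and 35.5 % after Thursday's.

By this reckoning, waiting in the asked flask takes 17 points. Friday's takes out 90 % of the target, and the rest still loses 1.7 points. Wednesday's adds 0.400 M of partner, which is more than the substrate I read as left, so the target can gain about 22.9 %. If all of that forms at once, I reckon 51.0 %, a change of −1.3 points. The objection is that the initiator may be dead, but a stop beside the partner's limit in both runs argues against that, so I keep this figure. The north run, hotter and with more substrate than the east run, reads a loss constant of 0.218 min⁻¹, 2.27 times the east value, so I expect no gain from Tuesday's heat. My choice is none.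

The forecast says 52 % (49 % to 55 %) at 4.0 min, 35 % after Thursday's, 36 % after Wednesday's and none as the best option, with "Added partner probably finds no live initiator", and on Wednesday's it differs from my 51.0 %.

The flask gives 50.1 %, then 31.7 % after Thursday's and 46.1 % after Wednesday's, and the best option is none. At 4.00 min it holds 27.7 % of over-reaction product, with 0 % of the partner free. Applying the kept share to 50.1 % gives 34.0 % after Thursday's, 2.3 points above the computed value.

    initiator → 2 initiating radical (k = 4.64 × 10⁻⁶ s⁻¹, Ea = 96.0 kJ mol⁻¹)
    substrate + second chain carrier → by-product + first chain carrier (k = 1.69 × 10⁶ M⁻¹ s⁻¹, Ea = 24.0 kJ mol⁻¹)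
    2 first chain carrier → ended chains A (k = 1.20 × 10⁹ M⁻¹ s⁻¹, Ea = 10.0 kJ mol⁻¹)
    coupling partner → decomposed reagent (k = 0.00276 s⁻¹, Ea = 85.0 kJ mol⁻¹)
    substrate + initiating radical → capped initiator + first chain carrier (k = 5.42 × 10⁶ M⁻¹ s⁻¹, Ea = 15.0 kJ mol⁻¹)
    target → over-reaction product (k = 0.00191 s⁻¹, Ea = 86.0 kJ mol⁻¹)
    2 second chain carrier → ended chains B (k = 1.50 × 10⁸ M⁻¹ s⁻¹, Ea = 13.0 kJ mol⁻¹)
    coupling partner + first chain carrier → target + second chain carrier (k = 8.29 × 10⁶ M⁻¹ s⁻¹, Ea = 8.00 kJ mol⁻¹)
    (constants at 40 °C)

The neighbour with 1.7 M of substrate can make 47.1 % by its partner charge, and the same kept share turns that into 31.9 % at 4.0 min. The computed result there is 29.6 %.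

All runs are calculated with made-up constants; scatter was added.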